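## Structural features

Glisoflavone is a 3-arylchromen-4-one: ring A is fused to the pyranone ring C, and ring B is attached through the C3–C1' bond instead of at C2. Ring A carries a methyl ether at C5, peri to the C4 carbonyl, and a free hydroxyl at C7. Ring B carries a catechol at C3'/C4' and a 3-methylbut-2-enyl (prenyl) chain at C5', ortho to the 4'-hydroxyl. There is no stereocentre in the target; the only stereochemical event is that C2 of a flavanone precursor is a stereocentre that vanishes, so racemic material suffices. The fragile groups are:
- the prenyl alkene, which is attacked by electrophilic oxidants, is hydrogenated, and under acid closes onto the 4'-hydroxyl to a chroman;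
- the catechol, which is oxidised to an ortho-quinone by air under base or by trivalent iodine;
- the 5-methyl ether, which is cleaved by chelating Lewis acids such as BBr3, BCl3 or AlCl3, and this excludes benzyl or isopropyl ethers as phenol protection;
- C2 of the chromone, which is opened by hydroxide or amines.

The real difficulty is to forge C3–C1' to a 1,3,4,5-tetrasubstituted ring B while four oxygen functions stay distinguishable and the prenyl group is kept away from every oxidant and strong acid. The key step exploits the C2–C3 edge of ring C. In a flavanone, C3 is the enolisable alpha-carbon of the C4 ketone, and C2 is benzylic and bonded to O1, so it can take up positive charge. The oxygen at C4', para to C1', lets ring B bridge and move from C2 to C3.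

## Logic of the disconnections

**12 to 11.** The three phenolic O–H bonds of 12 are replaced by O–Si bonds. The catechol and the ortho-prenylphenol of 12 tolerate neither oxidants, nor acid, nor chelating Lewis acids. The last unmasking should therefore be a neutral, fluoride-induced cleavage. The skeleton is not simplified, but every earlier step then works on a substrate without free phenols. The forward step must be buffered so that no catecholate is exposed to air and the chromone is not opened.

**11 to 9 and 10.** The aryl–CH2 bond at C5' is cut. The prenyl alkene could not survive the oxidant of the key step, so it has to enter afterwards, and an aryl bromide is an inert placeholder for it. The gain is that ring B becomes the substitution pattern of commercial 1. The forward coupling has to work on an electron-rich bromide flanked by a silyl ether, give the linear allylic isomer, and use neither fluoride nor aqueous base.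

**9 to 8 (key step).** The C3–C1' bond is cut and C1' is reconnected to C2, which turns the isoflavone into a flavanone. This is the one transformation that reduces the isoflavone problem to chalcone chemistry. The demand is that aryl migration beats loss of the C2 hydrogen, and that the protecting groups withstand an oxidant that sets free one equivalent of sulfonic acid. Methoxymethyl ethers on 8 would be the shortest choice, but hot sulfonic acid hydrolyses them, a ring B phenol freed in this way would be oxidised at once, and their final removal would need acid next to the prenylphenol. Therefore 8 and 9 carry triisopropylsilyl ethers, which are acid-stable, remain electron-donating, and are fluoride-labile.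

**8 to 7.** The three O–Si bonds are cut. Aryl silyl ethers do not survive the hydroxide of an aldol condensation, so they are put on only after ring C exists. The gain is that 7 is reachable by classical base and acid chemistry. The forward step must silylate the hindered 4'-hydroxyl completely without opening the flavanone.

**7 to 5 (through 6).** The O1–C2 bond is cut (retro oxa-Michael) and the three free phenols are replaced by acetals. A flavanone is the cyclised form of a 2'-hydroxychalcone, and acetal groups that serve the basic aldol come off under the same acid that starts the ring closure. The forward step relies on the chalcone–flavanone equilibrium lying on the flavanone side, which the 6'-methoxy group of the chalcone favours by twisting the enone out of plane.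

**5 to 2 and 4.** The enone C=C bond is cut (retro aldol condensation). This divides the molecule into two aromatic building blocks of similar size. The forward condensation needs every phenol masked except the chelated one.

**2 to 1 and 4 to 3.** The acetal O–CH2 bonds are cut. 1 is alkylated on both oxygens; 3 is alkylated only on the 4-hydroxyl, because the 2-hydroxyl is tied up in a hydrogen bond to the ketone.

## Other disconnections considered

**Alternative 1:** The cut runs through ring B at C2'–C3' and C5'–C6'. The chromon-3-yl vinamidinium salt A2 already holds C2', C1', C6' and the C3–C1' bond. It would be condensed under base with the unsymmetrical ketone A3. The carbonyl carbon of A3 becomes C4', and its two alpha-carbons become C3' (with the methoxymethoxy group) and C5' (with the prenyl chain). Two condensations with loss of two molecules of dimethylamine would close ring B as the 4'-phenol A1, and removal of the allyl and methoxymethyl groups would give 12.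
- In its favour: A2 is symmetrical about C1', so only one regioisomer of ring B can form. The prenyl chain arrives inside A3, so no tin reagent and no palladium coupling is needed and the alkene never meets an oxidant. The two catechol oxygens come out differentiated.
- Against it here: the C3–C1' problem is not solved but moved into the making of A2. That needs a two-carbon side chain on C3 of the chromone and chloromethyleneiminium conditions, which would also formylate C6 and C8 of the electron-rich ring A. C2 of the chromone in A2 is a vinylogous ester carbon that the alkoxide base and the liberated dimethylamine could attack, opening ring C. A3 is an alpha-alkoxy ketone prone to self-condensation. The end-game would need acid next to an ortho-prenylphenol and a separate deallylation.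
- Comparison: structurally it builds a benzene ring that the chosen plan buys complete with bromine and both oxygens. Mechanistically it forms two C–C bonds in one operation against one, but on a base-sensitive chromone, whereas the aryl shift runs under acid on a fully masked substrate. In step count, the separate preparations of A2 and A3 plus two deprotections would make it longer than eight steps. It is the better plan on two points: no organotin and no oxidant–alkene conflict. It also has no flavone by-product channel.

**Alternative 2:** The cut is the C3'–O bond. The mono-phenol A5 would be treated with 2-iodoxybenzoic acid, which delivers oxygen to the only free ortho carbon, C3' (the other is blocked by the prenyl chain). The resulting ortho-quinone would be reduced by Na2S2O4 in the same flask to the catechol A4, and acid would then remove the 7-O-methoxymethyl group to give 12.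
- In its favour: ring B can be introduced as a simple 4-oxygenated aryl unit, and no catechol has to be carried or protected. The regiochemistry is fixed by substitution. The oxidation is metal-free and parallels a late biosynthetic hydroxylation.
- Against it here: the oxidant meets the complete and most fragile molecule. An ortho-quinone flanked by a prenyl group can tautomerise to a quinone methide and close to a 2H-chromene, or add nucleophiles, before the reductant acts. The phenol of A5 is deactivated by the para chromonyl group. The cut deals with one oxygen only, so the C3–C1' bond and the prenyl group still need their own constructions on the way to A5.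
- Comparison: structurally the chosen route takes both ring B oxygens from commercial 1 and never oxidises a prenylated arene. Mechanistically both plans use hypervalent iodine, but in the chosen plan it acts on a substrate with neither alkene nor free phenol, and in the alternative on one that has both. In step economy the alternative is about equal and could be one step shorter because it needs fewer protecting groups; that, and the absence of a protecting-group exchange, are genuine points in its favour.

**Alternative 3:** The cut removes ring A at C4a–C5 and C8–C8a. The ketene acetal diene A8 would add across the brominated C5=C6 bond of the 3-aryl-5-bromopyran-4-one A7. Its nucleophilic CH2 terminus would bond to the oxygen-bearing beta-carbon (future C8a) and its acetal carbon to the bromine-bearing alpha-carbon (future C4a). Loss of HBr and methanol and hydrolysis of the silyl enol ether would aromatise ring A to A6, and acid would then unmask the catechol to give 12.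
- In its favour: the diene itself differentiates O5 from O7, so ring A needs no protecting-group chemistry. The bromine both steers the regiochemistry and is the leaving group for aromatisation. The prenyl group, already present in A7, never meets an oxidant.
- Against it here: the ring that is built is the simplest part of the molecule and is commercially available with the right oxygen pattern. A pyran-4-one is a vinylogous ester with some aromatic stabilisation and a reluctant dienophile, so the hydrolytically labile diene would need heat or a Lewis acid that threatens the methoxymethyl ethers and the prenyl group. The second enone double bond of A7 (C2=C3) is a possible competing site. A7 is an unsymmetrical 3,5-disubstituted pyranone with a fully elaborated ring B and would cost more steps than the whole chosen route up to 9.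
- Comparison: structurally it spends its main step on ring A, whereas the chosen plan spends it on the C3–C1' bond that defines an isoflavone. Mechanistically a cycloaddition–elimination forms two C–C bonds and an aromatic ring in one operation, which is more bond-forming power than the single bond of the aryl shift. In step count it would be clearly longer. It is equal to the chosen plan in fixing the O5/O7 pattern (bought there in 3) and better in having no oxidant in the presence of the alkene.

Key step: step 6

Remark 1: 2',4'-dihydroxy-6'-methoxyacetophenone (3) is taken to be a catalogue compound; this saves the protection and mono-methylation sequence that 2',4',6'-trihydroxyacetophenone would need.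

Remark 2: names and SMILES of all compounds were checked against each other and against the target and needed no correction. The bromine of 1 becomes C5' of the flavonoid, ortho to the 4'-oxygen. Only the 4'-oxygen is a resonance donor towards the migrating carbon C1'; the 3'-oxygen and the bromine are meta to it.

## Route

Step 1
Reactants: 1 3-bromo-4,5-dihydroxybenzaldehyde
Product: 2 3-bromo-4,5-bis(methoxymethoxy)benzaldehyde
Conditions: MOMCl (3 equiv), iPr2NEt, CH2Cl2, 0 °C to rt
Reagents that add atoms: chloromethyl methyl ether, COCCl
Why: Williamson-type O-alkylation of both phenoxides by the reactive alpha-chloro ether; the small electrophile reaches the 4-hydroxyl between bromine and oxygen, and the aldehyde is untouched.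

Step 2
Reactants: 3 2',4'-dihydroxy-6'-methoxyacetophenone
Product: 4 1-[2-hydroxy-6-methoxy-4-(methoxymethoxy)phenyl]ethanone
Conditions: MOMCl (1.1 equiv), iPr2NEt, CH2Cl2, 0 °C
Reagents that add atoms: chloromethyl methyl ether, COCCl
Why: Regioselective O-alkylation; the 4-hydroxyl is the more acidic and accessible one, whereas the 2-hydroxyl is held in a hydrogen bond to the ketone and stays free, as the later ring closure requires.

Step 3
Reactants: 2 3-bromo-4,5-bis(methoxymethoxy)benzaldehyde; 4 1-[2-hydroxy-6-methoxy-4-(methoxymethoxy)phenyl]ethanone
Product: 5 (E)-3-[3-bromo-4,5-bis(methoxymethoxy)phenyl]-1-[2-hydroxy-6-methoxy-4-(methoxymethoxy)phenyl]prop-2-en-1-one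
Conditions: KOH (50% aq.), EtOH, 0 °C to rt; then cold dilute HCl to pH 5–6
Reagents that add atoms: none
Why: Claisen–Schmidt aldol condensation; the methyl ketone enolate adds to the non-enolisable aldehyde and E1cB loss of water gives the conjugated E-enone, and in strong base the product rests as the chalcone phenoxide and does not cyclise; acetals and aryl bromide are inert to hydroxide.

Step 4
Reactants: 5 (E)-3-[3-bromo-4,5-bis(methoxymethoxy)phenyl]-1-[2-hydroxy-6-methoxy-4-(methoxymethoxy)phenyl]prop-2-en-1-one
Product: 7 rac-2-(3-bromo-4,5-dihydroxyphenyl)-7-hydroxy-5-methoxychroman-4-one, via MOM-free chalcone 6 (not isolated)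
Conditions: 3 M HCl, MeOH, 60 °C; then NaOAc, reflux, Ar
Reagents that add atoms: none
Why: Acid-catalysed acetal exchange with methanol frees the three phenols, and the 2'-hydroxyl then adds to the enone in a 6-endo-trig oxa-Michael closure that acetate buffering drives to the flavanone, favoured because the 6'-methoxy group twists the open enone. C2 forms without any control (racemate), which is harmless because this centre becomes trigonal in step 6.

Step 5
Reactants: 7 rac-2-(3-bromo-4,5-dihydroxyphenyl)-7-hydroxy-5-methoxychroman-4-one
Product: 8 rac-2-[3-bromo-4,5-bis(triisopropylsilyloxy)phenyl]-5-methoxy-7-(triisopropylsilyloxy)chroman-4-one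
Conditions: TIPSOTf (3.5 equiv), 2,6-lutidine, CH2Cl2, 0 °C to rt
Reagents that add atoms: triisopropylsilyl trifluoromethanesulfonate, CC(C)[Si](OS(=O)(=O)C(F)(F)F)(C(C)C)C(C)C
Why: O-Silylation of all three phenols; the silyl triflate is reactive enough for the 4'-hydroxyl between bromine and the 3'-silyloxy group, and the weak hindered base neither enolises the ketone appreciably nor opens the flavanone by beta-elimination.

Step 6
Reactants: 8 rac-2-[3-bromo-4,5-bis(triisopropylsilyloxy)phenyl]-5-methoxy-7-(triisopropylsilyloxy)chroman-4-one
Product: 9 3-[3-bromo-4,5-bis(triisopropylsilyloxy)phenyl]-5-methoxy-7-(triisopropylsilyloxy)chromen-4-one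
Conditions: PhI(OH)OTs (1.3 equiv), MeCN, 60 °C, Ar
Reagents that add atoms: none
Why: Trace acid from the reagent enolises the C4 ketone, and the enol carbon C3 attacks the electrophilic trivalent iodine on the face away from the C2 aryl group, so that a trans 3-[phenyl(tosyloxy)iodanyl]flavanone forms with loss of water. In the conformer with both substituents axial the C2–C1' bond is antiperiplanar to the C3–I bond; ring B then bridges C2 and C3 through C1' as a phenonium ion while iodobenzene, an exceptionally good leaving group, departs and the iodine returns to the monovalent state. Opening of the bridge on the C2 side leaves C1' bonded to C3 and a cation at C2 that O1 stabilises as an oxocarbenium ion, and loss of the C3 proton gives the chromone. The closest known reaction type is the oxidative 2,3-aryl migration of flavanones to isoflavones with PhI(OH)OTs or Tl(NO3)3, a relative of the alpha-tosyloxylation of ketones. No ring closes and no stereocentre is formed; the only stereocentre of 8, C2, becomes trigonal, which is why racemic 8 is sufficient. The step needs migration to beat 2,3-dehydrogenation to the flavone, direct displacement of iodobenzene by tosylate, and attack of the oxidant on the arenes: the 4'-silyloxy oxygen para to the migrating carbon stabilises the phenonium ion (bromine and the 3'-oxygen are meta and withdraw only weakly), and anti attack on the enol gives the trans iodane that the antiperiplanar shift requires. Acetonitrile is chosen because it is not nucleophilic: no C4 ketal forms, so ring A cannot migrate from C4 to C3 (the ring-contraction path of ketalising alcohol–orthoformate media), and the liberated TsOH finds no alcohol with which to solvolyse protecting groups. The triisopropylsilyl ethers withstand that acid and keep every phenol masked from the oxidant, and the substrate contains no alkene.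

Step 7
Reactants: 9 3-[3-bromo-4,5-bis(triisopropylsilyloxy)phenyl]-5-methoxy-7-(triisopropylsilyloxy)chromen-4-one; 10 tributyl(3-methylbut-2-enyl)stannane
Product: 11 5-methoxy-3-[3-(3-methylbut-2-enyl)-4,5-bis(triisopropylsilyloxy)phenyl]-7-(triisopropylsilyloxy)chromen-4-one
Conditions: Pd(PPh3)4 (10 mol%), DMF (degassed, amine-free), 95 °C, Ar
Reagents that add atoms: none
Why: Stille coupling; zerovalent palladium inserts into the C–Br bond, the allylic stannane transmetallates to the arylpalladium bromide (divalent palladium), and reductive elimination at the less hindered CH2 terminus of the allyl ligand gives the linear prenyl arene. The conditions are neutral and fluoride-free, so the silyl ethers and the chromone are untouched.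

Step 8
Reactants: 11 5-methoxy-3-[3-(3-methylbut-2-enyl)-4,5-bis(triisopropylsilyloxy)phenyl]-7-(triisopropylsilyloxy)chromen-4-one
Product: 12 glisoflavone, 3-[3,4-dihydroxy-5-(3-methylbut-2-enyl)phenyl]-7-hydroxy-5-methoxychromen-4-one
Conditions: Bu4NF, AcOH (1:1, 3.5 equiv), THF, 0 °C to rt, Ar
Reagents that add atoms: none
Why: Fluoride attacks silicon and expels the phenoxide, which acetic acid protonates at once, so that neither a catecholate is exposed to air nor the chromone to base. No acid strong enough to cyclise the ortho-prenylphenol and no Lewis acid that would cleave the 5-methyl ether is present.

## Compound list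

1 | 3-bromo-4,5-dihydroxybenzaldehyde | O=Cc1cc(O)c(O)c(Br)c1 | starting material
2 | 3-bromo-4,5-bis(methoxymethoxy)benzaldehyde | O=Cc1cc(OCOC)c(OCOC)c(Br)c1 | intermediate
3 | 2',4'-dihydroxy-6'-methoxyacetophenone | CC(=O)c1c(O)cc(O)cc1OC | starting material
4 | 1-[2-hydroxy-6-methoxy-4-(methoxymethoxy)phenyl]ethanone | CC(=O)c1c(O)cc(OCOC)cc1OC | intermediate
5 | (E)-3-[3-bromo-4,5-bis(methoxymethoxy)phenyl]-1-[2-hydroxy-6-methoxy-4-(methoxymethoxy)phenyl]prop-2-en-1-one | COc1cc(OCOC)cc(O)c1C(=O)/C=C/c1cc(Br)c(OCOC)c(OCOC)c1 | intermediate
6 | (E)-3-(3-bromo-4,5-dihydroxyphenyl)-1-(2,4-dihydroxy-6-methoxyphenyl)prop-2-en-1-one (formed and consumed in step 4, not isolated) | COc1cc(O)cc(O)c1C(=O)/C=C/c1cc(Br)c(O)c(O)c1 | intermediate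
7 | rac-2-(3-bromo-4,5-dihydroxyphenyl)-7-hydroxy-5-methoxychroman-4-one (racemic at C2) | COc1cc(O)cc2OC(c3cc(Br)c(O)c(O)c3)CC(=O)c12 | intermediate
8 | rac-2-[3-bromo-4,5-bis(triisopropylsilyloxy)phenyl]-5-methoxy-7-(triisopropylsilyloxy)chroman-4-one (racemic at C2) | COc1cc(O[Si](C(C)C)(C(C)C)C(C)C)cc2OC(c3cc(Br)c(O[Si](C(C)C)(C(C)C)C(C)C)c(O[Si](C(C)C)(C(C)C)C(C)C)c3)CC(=O)c12 | intermediate
9 | 3-[3-bromo-4,5-bis(triisopropylsilyloxy)phenyl]-5-methoxy-7-(triisopropylsilyloxy)chromen-4-one | COc1cc(O[Si](C(C)C)(C(C)C)C(C)C)cc2occ(-c3cc(Br)c(O[Si](C(C)C)(C(C)C)C(C)C)c(O[Si](C(C)C)(C(C)C)C(C)C)c3)c(=O)c12 | intermediate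
10 | tributyl(3-methylbut-2-enyl)stannane | CCCC[Sn](CCCC)(CCCC)CC=C(C)C | starting material
11 | 5-methoxy-3-[3-(3-methylbut-2-enyl)-4,5-bis(triisopropylsilyloxy)phenyl]-7-(triisopropylsilyloxy)chromen-4-one | COc1cc(O[Si](C(C)C)(C(C)C)C(C)C)cc2occ(-c3cc(CC=C(C)C)c(O[Si](C(C)C)(C(C)C)C(C)C)c(O[Si](C(C)C)(C(C)C)C(C)C)c3)c(=O)c12 | intermediate
12 | glisoflavone, 3-[3,4-dihydroxy-5-(3-methylbut-2-enyl)phenyl]-7-hydroxy-5-methoxychromen-4-one (no stereocentre) | COc1cc(O)cc2occ(-c3cc(O)c(O)c(CC=C(C)C)c3)c(=O)c12 | target

## Step count and least certain steps

Total step count: 8. Longest linear sequence: 7 steps (1 → 2 → 5 → 7 → 8 → 9 → 11 → 12; step 2 is the one-step side branch).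

**Step 6 (key step).** The most likely failure is loss of the C2 hydrogen in place of aryl migration (2,3-dehydrogenation), because the migrating ring has only one resonance donor and two weakly withdrawing meta substituents. Next most likely is partial loss of a ring B silyl group under the liberated TsOH, followed by oxidation of the freed phenol. Fallback: carry out the same aryl shift on the open-chain enone, where no dehydrogenation channel to a flavone exists. Setting out from 5, acetylation of the chelated phenol (Ac2O, pyridine, DMAP) should give the 2'-O-acetyl chalcone F1. PhI(OH)OTs in MeOH–HC(OMe)3 at 0 °C to rt should then add methanol at the benzylic carbon and shift ring B to the alpha-carbon as iodobenzene leaves, giving the rearranged dimethyl acetal F2. The short exposure to acid at or below room temperature is much milder for the acetals than hot acetonitrile. Hot methanolic HCl then removes the acetate and the three methoxymethyl groups and closes ring C by attack of the 2'-hydroxyl on the unmasked aldehyde carbon, giving 3-(3-bromo-4,5-dihydroxyphenyl)-7-hydroxy-5-methoxychromen-4-one F3. Silylation as in step 5 returns to the route at 9.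

**Step 7.** The likely failures are slow oxidative addition into the electron-rich C–Br bond beside a bulky silyl ether, which lets protodestannylation and reduction of the bromide compete, and allylic transposition in the coupling, which joins the tertiary carbon to the ring. Fallback: setting out from 9, Stille coupling with allyltributylstannane (Pd(PPh3)4, toluene, 100 °C) transmetallates more readily and has no regiochemical ambiguity, and should give the allyl isoflavone F4. Cross-metathesis with 2-methylbut-2-ene (second-generation Grubbs catalyst, CH2Cl2, 40 °C) then exchanges the terminal CH2 for CMe2 with loss of propene and returns to the route at 11. The chromone double bond is trisubstituted and electron-poor and should not take part.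

**Step 4.** The likely failures are incomplete ring closure, because chalcone and flavanone equilibrate, and aerobic oxidation of the free bromocatechol during prolonged heating. Fallback: separate the two events. Setting out from 5, NaOAc in refluxing EtOH closes the ring with the acetals still in place and should give the tris(methoxymethyl) flavanone F5, which has no oxidisable phenol and can be purified and recycled from unchanged 5. HCl in MeOH at 40 °C then removes the three acetals without the heating that reopens the ring and returns to the route at 7.

**Step 8.** The likely failures are oxidation of the catechol if the medium turns basic, sluggish cleavage of the hindered 4'-O–Si bond under buffered conditions, and opening of the chromone at C2 if unbuffered fluoride is used to force it. Fallback: unmask into a stable derivative first. Setting out from 11, Bu4NF in THF at 0 °C followed in the same flask by Ac2O traps each phenoxide as it forms and should give the air-stable glisoflavone triacetate F6, which can be purified without precautions. Transesterification with catalytic K2CO3 in degassed MeOH at 0 °C, quenched with AcOH, returns to the route at 12.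

## Further compounds

F1 | step 6 | (E)-3-[3-bromo-4,5-bis(methoxymethoxy)phenyl]-1-[2-acetoxy-6-methoxy-4-(methoxymethoxy)phenyl]prop-2-en-1-one | COc1cc(OCOC)cc(OC(C)=O)c1C(=O)/C=C/c1cc(Br)c(OCOC)c(OCOC)c1
F2 | step 6 | rac-1-[2-acetoxy-6-methoxy-4-(methoxymethoxy)phenyl]-2-[3-bromo-4,5-bis(methoxymethoxy)phenyl]-3,3-dimethoxypropan-1-one | COc1cc(OCOC)cc(OC(C)=O)c1C(=O)C(C(OC)OC)c1cc(Br)c(OCOC)c(OCOC)c1
F3 | step 6 | 3-(3-bromo-4,5-dihydroxyphenyl)-7-hydroxy-5-methoxychromen-4-one | COc1cc(O)cc2occ(-c3cc(Br)c(O)c(O)c3)c(=O)c12
F4 | step 7 | 3-[3-allyl-4,5-bis(triisopropylsilyloxy)phenyl]-5-methoxy-7-(triisopropylsilyloxy)chromen-4-one | COc1cc(O[Si](C(C)C)(C(C)C)C(C)C)cc2occ(-c3cc(CC=C)c(O[Si](C(C)C)(C(C)C)C(C)C)c(O[Si](C(C)C)(C(C)C)C(C)C)c3)c(=O)c12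
F5 | step 4 | rac-2-[3-bromo-4,5-bis(methoxymethoxy)phenyl]-5-methoxy-7-(methoxymethoxy)chroman-4-one | COc1cc(OCOC)cc2OC(c3cc(Br)c(OCOC)c(OCOC)c3)CC(=O)c12
F6 | step 8 | 7-acetoxy-3-[3,4-diacetoxy-5-(3-methylbut-2-enyl)phenyl]-5-methoxychromen-4-one | COc1cc(OC(C)=O)cc2occ(-c3cc(OC(C)=O)c(OC(C)=O)c(CC=C(C)C)c3)c(=O)c12
A1 | alternative 1 | 7-allyloxy-3-[4-hydroxy-3-(methoxymethoxy)-5-(3-methylbut-2-enyl)phenyl]-5-methoxychromen-4-one | COc1cc(OCC=C)cc2occ(-c3cc(OCOC)c(O)c(CC=C(C)C)c3)c(=O)c12
A2 | alternative 1 | N-[2-(7-allyloxy-5-methoxy-4-oxochromen-3-yl)-3-(dimethylamino)prop-2-enylidene]-N-methylmethanaminium hexafluorophosphate | CN(C)C=C(C=[N+](C)C)c1coc2cc(OCC=C)cc(OC)c2c1=O.F[P-](F)(F)(F)(F)F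
A3 | alternative 1 | 1-(methoxymethoxy)-6-methylhept-5-en-2-one | COCOCC(=O)CCC=C(C)C
A4 | alternative 2 | 3-[3,4-dihydroxy-5-(3-methylbut-2-enyl)phenyl]-5-methoxy-7-(methoxymethoxy)chromen-4-one | COc1cc(OCOC)cc2occ(-c3cc(O)c(O)c(CC=C(C)C)c3)c(=O)c12
A5 | alternative 2 | 3-[4-hydroxy-3-(3-methylbut-2-enyl)phenyl]-5-methoxy-7-(methoxymethoxy)chromen-4-one | COc1cc(OCOC)cc2occ(-c3ccc(O)c(CC=C(C)C)c3)c(=O)c12
A6 | alternative 3 | 3-[3,4-bis(methoxymethoxy)-5-(3-methylbut-2-enyl)phenyl]-7-hydroxy-5-methoxychromen-4-one | COc1cc(O)cc2occ(-c3cc(OCOC)c(OCOC)c(CC=C(C)C)c3)c(=O)c12
A7 | alternative 3 | 3-[3,4-bis(methoxymethoxy)-5-(3-methylbut-2-enyl)phenyl]-5-bromopyran-4-one | O=c1c(Br)cocc1-c1cc(OCOC)c(OCOC)c(CC=C(C)C)c1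
A8 | alternative 3 | 1,1-dimethoxy-3-(trimethylsilyloxy)buta-1,3-diene | COC(OC)=CC(=C)O[Si](C)(C)C
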